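## Retrosynthetic overview

1. The target comes from Markovnikov hydration of an 8-prenyl group and 7-O-methylation of (2S)-8-prenylpinocembrin. No ring is touched after the key step.
2. (2S)-8-Prenylpinocembrin comes from one open-chain precursor, a δ-hydroxy-β-diketone whose far end is a dioxinone (a masked acylketene). Rings C and A are both closed from it in one flask.
3. Ring order: ring B (phenyl) is bought. Ring C closes first (C2–OH onto the C8a ketone, loss of H2O), which leaves the C2–O bond untouched and fixes O1 next to the prenyl-bearing carbon. Ring A closes second (dioxinone to acylketene, C5–C4a closure, aromatisation).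
4. The open-chain precursor comes from C4–C4a bond formation between the terminal carbanion of a prenylated keto-dioxinone and ethyl (S)-3-hydroxy-3-phenylpropanoate, the only source of chirality.
5. The prenylated keto-dioxinone comes from the diketene–acetone adduct, acetyl chloride and prenyl bromide in one pot.

Assumption: atom labels (C2, C4a, C8a and so on) follow flavanone numbering in the open-chain compounds too, and the hydroxy ester is bought with at least 98% ee.

## Route

Step 1
Reactants: 1 2,2,6-trimethyl-4H-1,3-dioxin-4-one; 2 acetyl chloride; 3 prenyl bromide (1-bromo-3-methylbut-2-ene)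
Product: 5 2,2-dimethyl-6-(6-methyl-2-oxohept-5-en-3-yl)-4H-1,3-dioxin-4-one (racemic), via keto-dioxinone lithium enolate 4 (not isolated)
Conditions: 1 (2.1 equiv), LiN(iPr)2 (2.1 equiv), THF, −78 °C; 2 (1.0 equiv), −78 °C, 1 h; 3 (1.1 equiv), DMPU, −78 → 23 °C, 12 h
Reagents that add atoms: none
Why: Crossed Claisen C-acylation of the γ-lithiated dioxinone (the second equivalent of dienolate deprotonates the more acidic product, which shields 4 from over-acylation) is followed in the same flask by SN2 C-alkylation of this soft 1,3-dicarbonyl-type enolate by the allylic bromide; the new stereocentre forms racemic and is erased later when that carbon becomes aromatic C8.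

Step 2
Reactants: 5 2,2-dimethyl-6-(6-methyl-2-oxohept-5-en-3-yl)-4H-1,3-dioxin-4-one; 6 ethyl (3S)-3-hydroxy-3-phenylpropanoate
Product: 7 6-[(10S)-10-hydroxy-2-methyl-6,8-dioxo-10-phenyldec-2-en-5-yl]-2,2-dimethyl-4H-1,3-dioxin-4-one (both epimers at the prenyl-bearing carbon)
Conditions: 5 (1.3 equiv), LiN(iPr)2 (2.7 equiv), THF, −78 → −40 °C, 1 h; 6 (1.0 equiv) premixed with LiN(iPr)2 (1.0 equiv) in THF, added at −78 °C; −78 → −20 °C, 3 h; AcOH, −78 °C
Reagents that add atoms: none
Why: Dianion (Hauser–Harris type) crossed Claisen acylation: once the acidic methine is held as its enolate, the second deprotonation makes the terminal CH3 the most nucleophilic carbon, it attacks the ester of 6 (hydroxyl masked as lithium alkoxide), the released ethoxide converts the new β-diketone into its enolate and stops over-addition, and the carbinol carbon of 6 is a spectator that is carried through as (S).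

Step 3
Reactants: 7 6-[(10S)-10-hydroxy-2-methyl-6,8-dioxo-10-phenyldec-2-en-5-yl]-2,2-dimethyl-4H-1,3-dioxin-4-one
Product: 10 (2S)-5,7-dihydroxy-8-(3-methylbut-2-en-1-yl)-2-phenyl-2,3-dihydro-4H-chromen-4-one (glabranin), via dihydropyranone 8 (not isolated), via acylketene 9 (not isolated)
Conditions: PPTS (10 mol %), PhMe (0.01 M), 55 °C, 3 h; then reflux (111 °C) through a Soxhlet thimble of 4 Å molecular sieves, 2 h
Reagents that add atoms: none
Why: Proposed new method: mild acid first closes ring C by hemiketalisation of the C2 carbinol oxygen on the C8a ketone and loss of water (the known cyclodehydration of δ-hydroxy-β-diketones to 2,3-dihydro-4H-pyran-4-ones), which keeps the C2–O bond intact (retention, S), fixes O1 on the carbon next to prenyl-bearing C8 so that no 6-prenyl isomer can form, and blocks the enol oxygen that would otherwise trap the ketene as a 2-pyrone; after azeotropic removal of water, heating expels acetone by retro-hetero-Diels–Alder reaction (known dioxinone thermolysis), and acylketene 9, which through its C7 enol is a dienylketene, closes the C5–C4a bond by 6π electrocyclisation (or the equivalent C-acylation of the ring C enol ether) and tautomerises to the phloroglucinol ring A, the closest known reaction types being the ketene-generation/aromatisation cascades of diketo-dioxinones to resorcylates and the final step of the Danheiser benzannulation.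

Step 4
Reactants: 10 (2S)-5,7-dihydroxy-8-(3-methylbut-2-en-1-yl)-2-phenyl-2,3-dihydro-4H-chromen-4-one
Product: 11 (2S)-5-hydroxy-7-methoxy-8-(3-methylbut-2-en-1-yl)-2-phenyl-2,3-dihydro-4H-chromen-4-one
Conditions: MeOH (1.2 equiv), PPh3 (1.3 equiv), DIAD (1.3 equiv), THF, 0 → 23 °C
Reagents that add atoms: methanol CO
Why: Mitsunobu etherification under neutral conditions: only the free and more acidic 7-OH reacts because the 5-OH is locked in a hydrogen bond to the C4 carbonyl, and the absence of base avoids the retro-oxa-Michael ring opening that would racemise C2.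

Step 5
Reactants: 11 (2S)-5-hydroxy-7-methoxy-8-(3-methylbut-2-en-1-yl)-2-phenyl-2,3-dihydro-4H-chromen-4-one
Product: 12 (2S)-5-hydroxy-8-(3-hydroxy-3-methylbutyl)-7-methoxy-2-phenyl-2,3-dihydro-4H-chromen-4-one (target)
Conditions: Co(acac)2 (20 mol %), PhSiH3 (2.5 equiv), O2 (1 atm), THF, 23 °C
Reagents that add atoms: dioxygen O=O
Why: Mukaiyama hydration (hydrogen-atom transfer from a cobalt hydride to the trisubstituted alkene gives the tertiary radical, which is trapped by O2 and reduced to the alcohol) is Markovnikov-selective and neutral, leaves the ketone, chelated phenol and aryl ethers alone, and does not touch C2.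

## Compound list

1 | 2,2,6-trimethyl-4H-1,3-dioxin-4-one | CC1=CC(=O)OC(C)(C)O1 | starting material
2 | acetyl chloride | CC(=O)Cl | starting material
3 | prenyl bromide (1-bromo-3-methylbut-2-ene) | CC(C)=CCBr | starting material
4 | lithium enolate of 2,2-dimethyl-6-(2-oxopropyl)-4H-1,3-dioxin-4-one | [Li+].CC([O-])=CC1=CC(=O)OC(C)(C)O1 | intermediate
5 | 2,2-dimethyl-6-(6-methyl-2-oxohept-5-en-3-yl)-4H-1,3-dioxin-4-one (racemic) | CC(=O)C(CC=C(C)C)C1=CC(=O)OC(C)(C)O1 | intermediate
6 | ethyl (3S)-3-hydroxy-3-phenylpropanoate | CCOC(=O)C[C@H](O)c1ccccc1 | starting material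
7 | 6-[(10S)-10-hydroxy-2-methyl-6,8-dioxo-10-phenyldec-2-en-5-yl]-2,2-dimethyl-4H-1,3-dioxin-4-one (epimers at chain C5) | CC(C)=CCC(C(=O)CC(=O)C[C@H](O)c1ccccc1)C1=CC(=O)OC(C)(C)O1 | intermediate
8 | 2,2-dimethyl-6-{4-methyl-1-[(2S)-4-oxo-2-phenyl-3,4-dihydro-2H-pyran-6-yl]pent-3-en-1-yl}-4H-1,3-dioxin-4-one | CC(C)=CCC(C1=CC(=O)C[C@@H](c2ccccc2)O1)C1=CC(=O)OC(C)(C)O1 | intermediate
9 | 7-methyl-4-[(2S)-4-oxo-2-phenyl-3,4-dihydro-2H-pyran-6-yl]octa-1,6-diene-1,3-dione (acylketene) | CC(C)=CCC(C(=O)C=C=O)C1=CC(=O)C[C@@H](c2ccccc2)O1 | intermediate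
10 | (2S)-5,7-dihydroxy-8-(3-methylbut-2-en-1-yl)-2-phenyl-2,3-dihydro-4H-chromen-4-one | CC(C)=CCc1c(O)cc(O)c2c1O[C@H](c1ccccc1)CC2=O | intermediate
11 | (2S)-5-hydroxy-7-methoxy-8-(3-methylbut-2-en-1-yl)-2-phenyl-2,3-dihydro-4H-chromen-4-one | COc1cc(O)c2c(c1CC=C(C)C)O[C@H](c1ccccc1)CC2=O | intermediate
12 | (2S)-5-hydroxy-8-(3-hydroxy-3-methylbutyl)-7-methoxy-2-phenyl-2,3-dihydro-4H-chromen-4-one | COc1cc(O)c2c(c1CCC(C)(C)O)O[C@H](c1ccccc1)CC2=O | target

## Step count and risks

Total step count: 5.
Longest linear sequence: 5 steps (1 → 5 → 7 → 10 → 11 → 12).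

**Step 3 (double ring closure).**
- Risks: the ketene may be caught by residual water. It may also close on oxygen to a 2-pyrone if ring C is not complete before heating, or it may be too slow to attack C4a.
- The fallback sets out from 7 and comes back at 11. Stop after the PPTS stage and isolate 8.
- Heat 8 in toluene containing methanol so that the ketene is caught as methyl 7-methyl-3-oxo-4-[(2S)-4-oxo-2-phenyl-3,4-dihydro-2H-pyran-6-yl]oct-6-enoate F1.
- Convert the C7 ketone of F1 with HC(OMe)3 and catalytic H2SO4 into methyl (2E)-3-methoxy-7-methyl-4-[(2S)-4-oxo-2-phenyl-3,4-dihydro-2H-pyran-6-yl]octa-2,6-dienoate F2. In F2 the ester sits cis to the pyranone-bearing carbon and no acidic C6 proton remains.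
- Close ring A as an anionic vinylogous Dieckmann condensation (LiN(SiMe3)2, 1.05 equiv, THF, −78 °C, AcOH quench). The 7-methoxy group is already in place, so 11 forms directly and step 4 is not needed.

**Step 2 (dianion acylation by an enolisable β-hydroxy ester).**
- Risk: the carbanion may act as a base on the ester instead of adding to it.
- The fallback sets out from 6 (with 5 as partner) and comes back at 7. It makes the C4–C4a bond by aldol addition and oxidation instead of acylation.
- Silylate 6 (Et3SiCl, imidazole) to ethyl (3S)-3-phenyl-3-(triethylsilyloxy)propanoate F3.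
- Reduce F3 with iBu2AlH (CH2Cl2, −78 °C) to (3S)-3-phenyl-3-(triethylsilyloxy)propanal F4.
- Add doubly deprotonated 5 at −78 °C to get 6-[(10S)-8-hydroxy-2-methyl-6-oxo-10-phenyl-10-(triethylsilyloxy)dec-2-en-5-yl]-2,2-dimethyl-4H-1,3-dioxin-4-one F5.
- Oxidise F5 with Dess–Martin periodinane to 6-[(10S)-2-methyl-6,8-dioxo-10-phenyl-10-(triethylsilyloxy)dec-2-en-5-yl]-2,2-dimethyl-4H-1,3-dioxin-4-one F6.
- Remove the silyl group with HF·pyridine to reach 7.

**Step 1 (one-pot acylation and alkylation).**
- Risks: sluggish or O-selective alkylation of the lithium enolate, and double alkylation.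
- The fallback sets out from 1 and comes back at 5. It reverses the order of the two bond formations.
- Alkylate the hard γ-dienolate of 1 with 3 (LiN(iPr)2, DMPU, THF, −78 °C) to 2,2-dimethyl-6-(4-methylpent-3-en-1-yl)-4H-1,3-dioxin-4-one F7.
- Isolate F7, deprotonate it again at the γ-carbon, and C-acetylate with 2 to give 5.

Further compounds
F1 | step 3 | methyl 7-methyl-3-oxo-4-[(2S)-4-oxo-2-phenyl-3,4-dihydro-2H-pyran-6-yl]oct-6-enoate | COC(=O)CC(=O)C(CC=C(C)C)C1=CC(=O)C[C@@H](c2ccccc2)O1
F2 | step 3 | methyl (2E)-3-methoxy-7-methyl-4-[(2S)-4-oxo-2-phenyl-3,4-dihydro-2H-pyran-6-yl]octa-2,6-dienoate | COC(=O)/C=C(/OC)C(CC=C(C)C)C1=CC(=O)C[C@@H](c2ccccc2)O1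
F3 | step 2 | ethyl (3S)-3-phenyl-3-(triethylsilyloxy)propanoate | CCOC(=O)C[C@H](O[Si](CC)(CC)CC)c1ccccc1
F4 | step 2 | (3S)-3-phenyl-3-(triethylsilyloxy)propanal | O=CC[C@H](O[Si](CC)(CC)CC)c1ccccc1
F5 | step 2 | 6-[(10S)-8-hydroxy-2-methyl-6-oxo-10-phenyl-10-(triethylsilyloxy)dec-2-en-5-yl]-2,2-dimethyl-4H-1,3-dioxin-4-one | CC(C)=CCC(C(=O)CC(O)C[C@H](O[Si](CC)(CC)CC)c1ccccc1)C1=CC(=O)OC(C)(C)O1
F6 | step 2 | 6-[(10S)-2-methyl-6,8-dioxo-10-phenyl-10-(triethylsilyloxy)dec-2-en-5-yl]-2,2-dimethyl-4H-1,3-dioxin-4-one | CC(C)=CCC(C(=O)CC(=O)C[C@H](O[Si](CC)(CC)CC)c1ccccc1)C1=CC(=O)OC(C)(C)O1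
F7 | step 1 | 2,2-dimethyl-6-(4-methylpent-3-en-1-yl)-4H-1,3-dioxin-4-one | CC(C)=CCCC1=CC(=O)OC(C)(C)O1
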